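The runs are calculated for an exercise.

In the unit of one charge of E, the epsilon flask held 1.10 charges of Q, so on paper E was the limiting reagent, the one charged in the smaller amount.

| setting | epsilon | alpha | flask |
|---|---|---|---|
| E | 20 mM | 20 mM | 20 mM |
| Q | 22 mM | 44 mM | 22.0 mM |
| G | 1 mM | 1 mM | 1.0 mM |
| temperature | 100 °C | 106 °C | 100 °C |
| remark | the very flask that is asked about, followed so far | run made earlier |  |
| time |  |  | 30 h |

- epsilon (time / h: X / %, E / %): 2.00: 33.6, 63.0; 3.00: 40.0, 55.5; 4.00: 41.7, 53.5; 6.00: 41.8, 53.4; 10.0: 41.8, 53.4; 15.0: 41.4, 54.0; 25.0: 41.0, 53.9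
- alpha (time / h: X / %, E / %): 0.833: 26.0, 72.1; 1.33: 37.9, 59.5; 2.00: 47.6, 48.5; 3.00: 50.8, 44.8; 5.00: 51.0, 43.6; 6.00: 50.6, 44.6; 10.0: 50.6, 44.3

(readings scatter by 0.3 percentage points)

- what is taken out of X is counted as made
- what may be going on: E + G -> D; D -> Z; Q + Z <-> L; L -> G + X; Q -> J
- additions bring no volume worth counting

- south: at 30 h add Q, 50.0% of the amount charged, then wait 30 h
- west: at 30 h take out 90% of the X then present, then wait 30 h
- south-west: at 30 h raise the temperature by 15 K, then wait 30 h
- north-west: change nothing and wait 30 h more
- east: at 30 h add G, 100% of the amount charged, then wait 30 h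

* X, in percent of the E first charged, at 30 h
* the option that brings most further X ("none" if no option brings more than 2 percentage points) (south / west / south-west / north-west / east / none)
* X present, with what was taken out counted in, in percent of the E first charged, after south-west
* X present, with what was taken out counted in, in percent of the E first charged, after north-west

I first wrote the balance of E. After 10.0 h, epsilon read X 41.8% and E 53.4%. The missing 4.80% stood close to the catalyst's charge, 5.00% of the E charge, so I took that part to be sitting on the catalyst. Much E remained, yet X did not rise between 4.00 h, at 41.7%, and 25.0 h, at 41.0%. Each X takes one Q, so I turned to the balance of Q and carried one quantity, the Q yield, the share of the charged Q that ends in X. For epsilon it was 38.0%, and I put the other 62.0% down to J.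

The alpha flask looks nearly the same, with equal E and G, but it had twice the Q and ran hotter, at 106 °C. It stopped too, with E at 44.3% and X at 50.6%. Its Q yield was 23.0%, less than epsilon's, and its X read 8.8 percentage points above epsilon's, the net of more Q and more heat. Q and temperature changed together in alpha, so I could not part their effects.

I therefore reckoned from epsilon's yield, read at the temperature of this flask. South adds 50.0% of the Q charge, which gave me 21 points of the E charge. The options without fresh Q gave nothing by this rule, since the yield multiplies fresh Q. The forecast gave 41.5% for now, south as best, 41.5% after south-west and 41.5% after north-west, on the ground that “Only adding Q restarts turnover”.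

The flask gave 41.5%; south brought 26 points against my 21 points, and each other option brought 0 points, leaving 41.5% after south-west and 41.5% after north-west.

    E + G → D (k = 11.0 /M/min, Ea = 56.0 kJ/mol)
    D → Z (k = 0.190 /min, Ea = 102 kJ/mol)
    Q + Z ⇌ L (K = 85.0 /M, k = 930 /M/min, Ea = 66.0 kJ/mol, ΔH = −3.00 kJ/mol)
    L → G + X (k = 0.450 /min, Ea = 98.0 kJ/mol)
    Q → J (k = 0.0110 /min, Ea = 127 kJ/mol)
    (constants at 100 °C)

After 30.0 h, free Q stood at 0% of its charge, and Z held 100% of the catalyst. Moved alone, Q shifted the answer for now by 5 points at 17.7 mM or 27.1 mM. Put on the flask with 80 mM of E and the same Q, the yield gave 10.4% of that E, and that flask gave 12.3%.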